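**Plan**

- Retrosynthesis: the gallate ester C–O bond and the twelve benzyl ethers are cut first, then the upper C2–ring B bond (aryl added to a C2 oxocarbenium ion). Next, in one operation, upper C4–C3 and O1–C2 are cut (hetero-Diels–Alder), and last the lower C8–upper C4 bond (aryllithium plus aldehyde).
- Enabling feature: in upper ring C, O1–C8a–C4a–C4 is a latent 1-oxadiene, the ortho-quinone methide of upper ring A with lower C8 on the methide carbon C4. C3–C2 is a latent vinyl ether once ring B is taken off C2.
- Forward: commercial (−)-epigallocatechin is pentabenzylated, brominated at C8 and silylated at O3. Its 8-lithio form adds to a phloroglucinaldehyde aryl tert-butyl carbonate, and the benzhydrol is converted into the quinone methide, which closes upper ring C as a 2-alkoxy acetal. Ring B is then placed on C2, followed by desilylation, galloylation (the gallate enters only here) and hydrogenolysis.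
- Stereochemistry: lower C2 and C3 (2R,3R) come unchanged from epigallocatechin. Upper C4 (R) comes from the (1S,2R)-2-phenylcyclohexyl vinyl ether (endo addition to the E-methide on the face away from the phenyl group). Upper C2 (S) comes from arylzinc attack anti to the C4 aryl (2,4-trans).

Key step: step 8

Assumption: the vinyl ether is taken to react in its s-trans conformation on the face away from the phenyl group and the methide to be E, and on this model the (1S,2R) auxiliary leads to 4R; compounds 9 and 12 are mixtures of carbinol epimers that converge at the planar methide 13.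

**Route**

Step 1
Reactants: 1 (−)-epigallocatechin
Product: 2 (2R,3R)-5,7-bis(benzyloxy)-2-[3,4,5-tris(benzyloxy)phenyl]chroman-3-ol (penta-O-benzyl-epigallocatechin)
Conditions: BnBr (5.5 equiv), K2CO3 (6 equiv), degassed DMF, Ar, dark, 0 °C → rt
Reagents that add atoms: benzyl bromide, BrCc1ccccc1
Why: Williamson etherification of the five phenols, which K2CO3 deprotonates while the secondary 3-hydroxyl stays free, run cold and oxygen-free with the electrophile present before the base so that O-benzylation outruns pyrogallol oxidation and the base-induced C2 epimerisation of free catechins; both stereocentres are not touched.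

Step 2
Reactants: 2 penta-O-benzyl-epigallocatechin
Product: 3 (2R,3R)-5,7-bis(benzyloxy)-8-bromo-2-[3,4,5-tris(benzyloxy)phenyl]chroman-3-ol
Conditions: NBS (1.0 equiv), CH2Cl2, −78 °C → rt
Reagents that add atoms: N-bromosuccinimide, O=C1CCC(=O)N1Br
Why: Electrophilic aromatic bromination; for 5,7-di-O-benzyl flavan-3-ols NBS is known to select C8 of the phloroglucinol ring over C6 and over the less activated tribenzyloxyphenyl ring.

Step 3
Reactants: 3 8-bromo alcohol
Product: 4 3-O-tert-butyldimethylsilyl ether of 3
Conditions: TBSOTf, 2,6-lutidine, CH2Cl2, 0 °C → rt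
Reagents that add atoms: tert-butyldimethylsilyl trifluoromethanesulfonate, CC(C)(C)[Si](C)(C)OS(=O)(=O)C(F)(F)F
Why: Silylation of the hindered axial secondary alcohol with a silyl triflate gives an O3 protecting group that tolerates organolithium, Grignard and cold BF3·OEt2 and is orthogonal to the benzyl ethers.

Step 4
Reactants: 5 2,4,6-trihydroxybenzaldehyde
Product: 6 2,4-bis(benzyloxy)-6-hydroxybenzaldehyde
Conditions: BnBr (2.1 equiv), K2CO3, DMF, 0 °C → rt
Reagents that add atoms: benzyl bromide, BrCc1ccccc1
Why: Williamson etherification in which the para hydroxyl and one ortho hydroxyl react while the last ortho hydroxyl, held in a hydrogen bond to the formyl group, is the least nucleophilic, the usual selectivity for 2,4,6-trihydroxyaryl carbonyl compounds.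

Step 5
Reactants: 6 2,4-bis(benzyloxy)-6-hydroxybenzaldehyde
Product: 7 tert-butyl 3,5-bis(benzyloxy)-2-formylphenyl carbonate
Conditions: Boc2O, i-Pr2NEt, DMAP (cat.), THF, 0 °C → rt
Reagents that add atoms: di-tert-butyl dicarbonate, CC(C)(C)OC(=O)OC(=O)OC(C)(C)C
Why: DMAP-catalysed O-acylation of the phenol with Boc2O gives the aryl tert-butyl carbonate that later serves as the internal trigger for methide formation.

Step 6
Reactants: 4 3-O-silylated 8-bromide; 7 aryl carbonate aldehyde
Product: 9 benzhydrol joining lower C8 to the upper ring A that bears the ortho aryl tert-butyl carbonate (mixture of carbinol epimers), via 8-lithio lower unit 8 (not isolated)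
Conditions: 4, n-BuLi, THF, −78 °C; then 7, −78 °C; AcOH/THF quench at −78 °C; Et3N-buffered silica
Reagents that add atoms: none
Why: Bromine–lithium exchange followed by 1,2-addition of the aryllithium to the aldehyde, which at −78 °C is far more electrophilic than the aryl carbonate; the lithium alkoxide is protonated cold before Boc transfer and elimination can set in, and the new carbinol centre needs no control because it becomes planar in step 8.

Step 7
Reactants: 10 (1S,2R)-2-phenylcyclohexanol
Product: 11 (1S,2R)-2-phenylcyclohexyl vinyl ether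
Conditions: ethyl vinyl ether (solvent), Hg(OAc)2 (cat.), reflux; then K2CO3
Reagents that add atoms: ethyl vinyl ether, C=COCC
Why: Hg(OAc)2-catalysed transetherification (vinyl exchange) moves the vinyl group onto the auxiliary oxygen without breaking the carbinol C–O bond, so both stereocentres are retained.

Step 8
Reactants: 9 benzhydrol; 11 (1S,2R)-2-phenylcyclohexyl vinyl ether
Product: 14 (2R,4R)-2-alkoxy-4-arylchroman acetal (upper ring C closed), via benzylic carbonate magnesium phenoxide 12 (not isolated), via ortho-quinone methide 13 (not isolated)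
Conditions: 11 (4 equiv), t-BuMgCl (1.05 equiv), toluene, −78 °C → rt
Reagents that add atoms: none
Why: t-BuMgCl deprotonates the carbinol of 9, the chloromagnesium alkoxide takes the Boc group from the neighbouring phenol oxygen through a six-membered transition state to give 12, and the magnesium phenoxide then expels tert-butyl carbonate in a 1,4-elimination to give the E-configured ortho-quinone methide 13 of upper ring A, with the lower aryl on the side of the 5-benzyloxy group and away from the magnesium-bound oxygen. The closest known reaction type is the inverse-electron-demand hetero-Diels–Alder reaction of magnesium-generated ortho-quinone methides with enol ethers, 2-phenylcyclohexyl vinyl ethers included, which gives 2-alkoxy-4-substituted chromans. Upper ring C closes by a concerted, asynchronous [4+2] cycloaddition of the four-atom oxadiene O1–C8a–C4a–C4 with the two-carbon alkene, C4 bonding to the unsubstituted CH2 carbon and O1 to the alkoxy-bearing carbon, which restores the aromaticity of ring A. C4 (R) is controlled by the auxiliary: the vinyl ether reacts in its s-trans conformation with the carbinol C–H in the enol-ether plane, the phenyl ring covers the Si face of the oxygen-bearing alkene carbon, and endo approach of the E-methide to the open Re face should give 4R, while C2 (R, cis to the C4 aryl) follows from the endo arrangement and is erased in step 10. The step needs regioselectivity, which the opposed polarisation of the two partners secures, endo selectivity, which the preference of the alkoxy group to lie under the oxadiene at low temperature secures, and facial selectivity, which the auxiliary secures; the vinyl ether is used in excess so that cycloaddition outruns methide dimerisation.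

Step 9
Reactants: 15 4-bromo-1,2-bis(benzyloxy)benzene
Product: 17 3,4-bis(benzyloxy)phenylzinc chloride (used as a solution), via 3,4-bis(benzyloxy)phenyllithium 16 (not isolated)
Conditions: n-BuLi, THF, −78 °C; ZnCl2 (1.0 equiv), −78 °C → rt; THF replaced by toluene
Reagents that add atoms: zinc chloride, Cl[Zn]Cl
Why: Bromine–lithium exchange followed by transmetalation of the aryllithium onto one equivalent of ZnCl2 gives the arylzinc chloride (as its LiCl adduct), which once the coordinating THF is removed is nucleophilic enough for oxocarbenium ions yet tolerant of BF3·OEt2 at low temperature.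

Step 10
Reactants: 14 chroman acetal; 17 arylzinc chloride
Product: 19 fully benzylated 3-O-silyl (2S,4R)-flavan-(4→8)-epigallocatechin, via chroman oxocarbenium ion 18 (not isolated)
Conditions: 17 (2 equiv), BF3·OEt2 (2.5 equiv), CH2Cl2/toluene, −78 → −30 °C; aq. NaHCO3
Reagents that add atoms: none
Why: Lewis-acid-promoted substitution of a cyclic acetal by an arylzinc reagent, the C-arylation known for glycosyl oxocarbenium ions, in which BF3·OEt2 ionises the exocyclic C2–O bond to oxocarbenium ion 18 and the aryl group adds to the nearly planar cation on the face opposite the C4 aryl, which sits pseudoaxial to avoid peri strain with the 5-benzyloxy group and shields its own face, so that the 2,4-trans flavan with 2S is formed.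

Step 11
Reactants: 19 silyl ether
Product: 20 free 3-ol of the benzylated dimer
Conditions: HF·pyridine, pyridine/THF, 0 °C → rt
Reagents that add atoms: none
Why: Fluoride-driven desilylation under buffered conditions cleaves only the Si–O bond, leaving the benzyl ethers and all four stereocentres as they are.

Step 12
Reactants: 20 free 3-ol; 21 3,4,5-tris(benzyloxy)benzoic acid
Product: 22 dodeca-O-benzyl target (3-O-galloyl ester)
Conditions: DCC, DMAP, CH2Cl2, rt
Reagents that add atoms: none
Why: Steglich esterification, the standard way to galloylate the axial 3-hydroxyl of benzylated epi-series flavan-3-ols; the C3–O bond is not broken, so configuration is retained.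

Step 13
Reactants: 22 dodeca-O-benzyl target
Product: 23 target CNP0190017.1
Conditions: H2 (1 atm), Pd(OH)2/C, THF/MeOH, rt; filtration under Ar, lyophilisation
Reagents that add atoms: none
Why: Catalytic hydrogenolysis of the twelve benzyl ethers over Pd(OH)2/C, conditions under which the gallate ester, the ring C benzylic C–O bonds and the C4–C8 bond of benzylated flavan-3-ol oligomers are known to persist; no stereocentre is touched.

**Compound list**

1 | (−)-epigallocatechin, (2R,3R) | O[C@@H]1Cc2c(O)cc(O)cc2O[C@@H]1c1cc(O)c(O)c(O)c1 | starting material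
2 | (2R,3R)-5,7-bis(benzyloxy)-2-[3,4,5-tris(benzyloxy)phenyl]chroman-3-ol | O[C@@H]1Cc2c(OCc3ccccc3)cc(OCc3ccccc3)cc2O[C@@H]1c1cc(OCc3ccccc3)c(OCc3ccccc3)c(OCc3ccccc3)c1 | intermediate
3 | (2R,3R)-5,7-bis(benzyloxy)-8-bromo-2-[3,4,5-tris(benzyloxy)phenyl]chroman-3-ol | O[C@@H]1Cc2c(OCc3ccccc3)cc(OCc3ccccc3)c(Br)c2O[C@@H]1c1cc(OCc3ccccc3)c(OCc3ccccc3)c(OCc3ccccc3)c1 | intermediate
4 | 3-O-tert-butyldimethylsilyl ether of 3, (2R,3R) | CC(C)(C)[Si](C)(C)O[C@@H]1Cc2c(OCc3ccccc3)cc(OCc3ccccc3)c(Br)c2O[C@@H]1c1cc(OCc3ccccc3)c(OCc3ccccc3)c(OCc3ccccc3)c1 | intermediate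
5 | 2,4,6-trihydroxybenzaldehyde | O=Cc1c(O)cc(O)cc1O | starting material
6 | 2,4-bis(benzyloxy)-6-hydroxybenzaldehyde | O=Cc1c(O)cc(OCc2ccccc2)cc1OCc1ccccc1 | intermediate
7 | tert-butyl 3,5-bis(benzyloxy)-2-formylphenyl carbonate | CC(C)(C)OC(=O)Oc1cc(OCc2ccccc2)cc(OCc2ccccc2)c1C=O | intermediate
8 | 8-lithio derivative of 4 (aryllithium), (2R,3R) | CC(C)(C)[Si](C)(C)O[C@@H]1Cc2c(OCc3ccccc3)cc(OCc3ccccc3)c([Li])c2O[C@@H]1c1cc(OCc3ccccc3)c(OCc3ccccc3)c(OCc3ccccc3)c1 | intermediate (not isolated)
9 | benzhydrol: lower C8–CH(OH)–[2,4-bis(benzyloxy)-6-(tert-butoxycarbonyloxy)phenyl], lower unit (2R,3R), carbinol epimers | CC(C)(C)[Si](C)(C)O[C@@H]1Cc2c(OCc3ccccc3)cc(OCc3ccccc3)c(C(O)c3c(OC(=O)OC(C)(C)C)cc(OCc4ccccc4)cc3OCc3ccccc3)c2O[C@@H]1c1cc(OCc3ccccc3)c(OCc3ccccc3)c(OCc3ccccc3)c1 | intermediate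
10 | (1S,2R)-2-phenylcyclohexanol | O[C@H]1CCCC[C@@H]1c1ccccc1 | starting material
11 | (1S,2R)-2-phenylcyclohexyl vinyl ether | C=CO[C@H]1CCCC[C@@H]1c1ccccc1 | intermediate
12 | chloromagnesium phenoxide of the benzylic tert-butyl carbonate formed from 9 by Boc transfer (carbinol epimers) | CC(C)(C)[Si](C)(C)O[C@@H]1Cc2c(OCc3ccccc3)cc(OCc3ccccc3)c(C(OC(=O)OC(C)(C)C)c3c(O[Mg]Cl)cc(OCc4ccccc4)cc3OCc3ccccc3)c2O[C@@H]1c1cc(OCc3ccccc3)c(OCc3ccccc3)c(OCc3ccccc3)c1 | intermediate (not isolated)
13 | E ortho-quinone methide of upper ring A: 3,5-bis(benzyloxy)-6-(arylmethylidene)cyclohexa-2,4-dien-1-one with the lower unit (2R,3R) as the aryl group | CC(C)(C)[Si](C)(C)O[C@@H]1Cc2c(OCc3ccccc3)cc(OCc3ccccc3)c(/C=C3/C(=O)C=C(OCc4ccccc4)C=C3OCc3ccccc3)c2O[C@@H]1c1cc(OCc3ccccc3)c(OCc3ccccc3)c(OCc3ccccc3)c1 | intermediate (not isolated)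
14 | chroman acetal: upper (2R,4R)-5,7-bis(benzyloxy)-2-{[(1S,2R)-2-phenylcyclohexyl]oxy}chroman-4-yl on C8 of the lower (2R,3R) unit, 2,4-cis | CC(C)(C)[Si](C)(C)O[C@@H]1Cc2c(OCc3ccccc3)cc(OCc3ccccc3)c([C@@H]3C[C@H](O[C@H]4CCCC[C@@H]4c4ccccc4)Oc4cc(OCc5ccccc5)cc(OCc5ccccc5)c43)c2O[C@@H]1c1cc(OCc3ccccc3)c(OCc3ccccc3)c(OCc3ccccc3)c1 | intermediate
15 | 4-bromo-1,2-bis(benzyloxy)benzene | Brc1ccc(OCc2ccccc2)c(OCc2ccccc2)c1 | starting material
16 | 3,4-bis(benzyloxy)phenyllithium | [Li]c1ccc(OCc2ccccc2)c(OCc2ccccc2)c1 | intermediate (not isolated)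
17 | 3,4-bis(benzyloxy)phenylzinc chloride | Cl[Zn]c1ccc(OCc2ccccc2)c(OCc2ccccc2)c1 | intermediate
18 | chroman oxocarbenium ion (O1=C2 cation) of the upper unit, C4 as in 14 | CC(C)(C)[Si](C)(C)O[C@@H]1Cc2c(OCc3ccccc3)cc(OCc3ccccc3)c([C@@H]3CC=[O+]c4cc(OCc5ccccc5)cc(OCc5ccccc5)c43)c2O[C@@H]1c1cc(OCc3ccccc3)c(OCc3ccccc3)c(OCc3ccccc3)c1 | intermediate (not isolated)
19 | upper (2S,4R)-5,7-bis(benzyloxy)-2-[3,4-bis(benzyloxy)phenyl]chroman-4-yl on C8 of the lower (2R,3R) 3-O-TBS unit, 2,4-trans | CC(C)(C)[Si](C)(C)O[C@@H]1Cc2c(OCc3ccccc3)cc(OCc3ccccc3)c([C@@H]3C[C@@H](c4ccc(OCc5ccccc5)c(OCc5ccccc5)c4)Oc4cc(OCc5ccccc5)cc(OCc5ccccc5)c43)c2O[C@@H]1c1cc(OCc3ccccc3)c(OCc3ccccc3)c(OCc3ccccc3)c1 | intermediate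
20 | 3-ol obtained from 19 by desilylation | O[C@@H]1Cc2c(OCc3ccccc3)cc(OCc3ccccc3)c([C@@H]3C[C@@H](c4ccc(OCc5ccccc5)c(OCc5ccccc5)c4)Oc4cc(OCc5ccccc5)cc(OCc5ccccc5)c43)c2O[C@@H]1c1cc(OCc3ccccc3)c(OCc3ccccc3)c(OCc3ccccc3)c1 | intermediate
21 | 3,4,5-tris(benzyloxy)benzoic acid | OC(=O)c1cc(OCc2ccccc2)c(OCc2ccccc2)c(OCc2ccccc2)c1 | starting material
22 | dodeca-O-benzyl target: 3-O-[3,4,5-tris(benzyloxy)benzoyl] ester of 20 | O=C(O[C@@H]1Cc2c(OCc3ccccc3)cc(OCc3ccccc3)c([C@@H]3C[C@@H](c4ccc(OCc5ccccc5)c(OCc5ccccc5)c4)Oc4cc(OCc5ccccc5)cc(OCc5ccccc5)c43)c2O[C@@H]1c1cc(OCc3ccccc3)c(OCc3ccccc3)c(OCc3ccccc3)c1)c1cc(OCc3ccccc3)c(OCc3ccccc3)c(OCc3ccccc3)c1 | intermediate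
23 | CNP0190017.1: (2S,4R)-5,7,3',4'-tetrahydroxyflavan-(4→8)-(−)-epigallocatechin 3-O-gallate | O=C(O[C@@H]1Cc2c(O)cc(O)c([C@@H]3C[C@@H](c4ccc(O)c(O)c4)Oc4cc(O)cc(O)c43)c2O[C@@H]1c1cc(O)c(O)c(O)c1)c1cc(O)c(O)c(O)c1 | target

**Count**

Total steps: 13. Longest linear sequence: 9 steps (1, 2, 3, 6, 8, 10, 11, 12, 13).

**Steps most likely to fail**

Step 8. The chiral lower unit on the methide carbon and the auxiliary may be mismatched, the methide may form as an E/Z mixture, or it may dimerise before it is trapped, so that facial selectivity at C4 is poor. Should the observed sense simply be opposite to the model, the enantiomeric alcohol would be used in step 7. If selectivity is low with either auxiliary, reagent control would be abandoned. Starting from 9, the methide would be generated with t-BuMgCl as before but trapped with achiral ethyl vinyl ether. The C4-epimeric 2-ethoxy acetals are diastereomers because of the two fixed centres of the lower unit and would be separated by chromatography. The (2R,4R)-2-ethoxy acetal F1 would then be carried through the arylation of step 10, with ethanol in place of the auxiliary alcohol as leaving group, coming back to the route at 19.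

Step 10. Ionisation may occur at the endocyclic C2–O1 bond (ring opening toward the phenol) instead of the exocyclic one, aryl transfer from zinc may be slow beside decomposition of the cation, or the 2,4-trans preference may erode. Starting from 14, the acetal would be hydrolysed with dilute acid (PPTS, acetone/water), which also returns the auxiliary alcohol, to give the lactol F2. Addition of 3,4-bis(benzyloxy)phenylmagnesium bromide F3 (from 15 and Mg in THF) to the open hydroxy-aldehyde form would give the phenol–benzylic alcohol diol F4. Acid-catalysed cycloetherification of F4 (cat. TsOH, CH2Cl2, 0 °C) through the benzylic cation stabilised by the dibenzyloxyphenyl ring should close ring C under thermodynamic control to the 2,4-trans flavan, coming back to the route at 19.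

Step 6. Addition of the doubly ortho-substituted aryllithium to the doubly ortho-substituted aldehyde may be slow, the aryllithium may attack the carbonate, or Boc transfer and methide formation may set in before the quench; the electron-rich benzhydrol may also ionise during isolation. The C–C bond formation would then be separated from the labile carbonate. Starting from 4 (lithiated to 8 as before) and from 6, converted with NaH in THF into sodium 3,5-bis(benzyloxy)-2-formylphenoxide F5, addition at −78 → 0 °C would give the ortho-hydroxybenzhydrol F6. Chemoselective carbonate formation at the phenol (Boc2O, i-Pr2NEt, cat. DMAP, CH2Cl2, −20 °C), which is much faster than acylation of the hindered secondary carbinol, comes back to the route at 9.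

**Further compounds**

F1 | step 8 | (2R,4R)-2-ethoxy-4-arylchroman acetal (ethyl analogue of 14) | CC(C)(C)[Si](C)(C)O[C@@H]1Cc2c(OCc3ccccc3)cc(OCc3ccccc3)c([C@@H]3C[C@H](OCC)Oc4cc(OCc5ccccc5)cc(OCc5ccccc5)c43)c2O[C@@H]1c1cc(OCc3ccccc3)c(OCc3ccccc3)c(OCc3ccccc3)c1
F2 | step 10 | (4R)-4-arylchroman-2-ol lactol (anomers) | CC(C)(C)[Si](C)(C)O[C@@H]1Cc2c(OCc3ccccc3)cc(OCc3ccccc3)c([C@@H]3CC(O)Oc4cc(OCc5ccccc5)cc(OCc5ccccc5)c43)c2O[C@@H]1c1cc(OCc3ccccc3)c(OCc3ccccc3)c(OCc3ccccc3)c1
F3 | step 10 | 3,4-bis(benzyloxy)phenylmagnesium bromide | Br[Mg]c1ccc(OCc2ccccc2)c(OCc2ccccc2)c1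
F4 | step 10 | ring-opened diol: 1-[3,4-bis(benzyloxy)phenyl]-3-[2,4-bis(benzyloxy)-6-hydroxyphenyl]-3-(lower unit C8)propan-1-ol, carbinol epimers | CC(C)(C)[Si](C)(C)O[C@@H]1Cc2c(OCc3ccccc3)cc(OCc3ccccc3)c([C@H](CC(O)c3ccc(OCc4ccccc4)c(OCc4ccccc4)c3)c3c(O)cc(OCc4ccccc4)cc3OCc3ccccc3)c2O[C@@H]1c1cc(OCc3ccccc3)c(OCc3ccccc3)c(OCc3ccccc3)c1
F5 | step 6 | sodium 3,5-bis(benzyloxy)-2-formylphenoxide | [Na+].[O-]c1cc(OCc2ccccc2)cc(OCc2ccccc2)c1C=O
F6 | step 6 | ortho-hydroxybenzhydrol (9 without the Boc group), carbinol epimers | CC(C)(C)[Si](C)(C)O[C@@H]1Cc2c(OCc3ccccc3)cc(OCc3ccccc3)c(C(O)c3c(O)cc(OCc4ccccc4)cc3OCc3ccccc3)c2O[C@@H]1c1cc(OCc3ccccc3)c(OCc3ccccc3)c(OCc3ccccc3)c1
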